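# Proposed total synthesis of CNP0260455.1 by two-carbon ring expansion of the isoprene cyclodimer

## Analysis of the target

The target is a germacrane-type sesquiterpenoid triester built on a single ten-membered carbocycle, numbered here C1 (epoxide CH), C2 (CH2), C3 (angeloyloxy), C4 (epoxide C–CH3), C5 (epoxide CH), C6 (CH2), C7 (isopropenyl), C8 (acetoxy), C9 (angeloyloxy) and C10 (epoxide C–CH3), with oxiranes across C1–C10 and C4–C5. Eight ring carbons are stereogenic, (1R,3S,4S,5S,7R,8S,9S,10R), and in both epoxides the two ring bonds are cis, so each descends from a ring-cis trisubstituted olefin. With the ring drawn flat, the substituents at C3, C7, C8 and C9 lie on one face, the 1,10-epoxide oxygen lies on that same face (cis to O9) and the 4,5-epoxide oxygen on the other (trans to O3). The sensitive groups are the two angelates (Z to E isomerisation to tiglates), the C8 acetate next to another oxygenated carbon (acyl migration), the two trisubstituted epoxides (transannular opening under acid) and the isopropenyl group (a second site for electrophilic oxidants). The difficulty is a medium ring with eight stereocentres and few rigid relays, and four oxygenated carbons that must be told apart: C3 and C9 carry the same ester but opposite epoxide relationships. The strategy rests on one observation: at the olefin level the chain C9–C10(CH3)=C1–C2–C3–C4(CH3)=C5–C6 is a head-to-tail isoprene dimer with both double bonds ring-cis. That is the skeleton of 1,5-dimethylcycloocta-1,5-diene with C6 bonded to C9, so only C7–C8 has to be inserted between C6 and C9, and C3 and C9 are the allylic carbons next to the methyl-bearing olefin carbons.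

## Retrosynthetic reasoning

**C9–O acyl bond (21 to 20 and 16).** The angelate on the most hindered hydroxyl is put on last, so that this isomerisation-prone ester sees no further chemistry and the free C9 hydroxyl stays available to direct the second epoxidation. The acyl donor is the pre-formed mixed anhydride 16, which transfers the angeloyl group without a nucleophilic catalyst.

**C1–C10 epoxide (20 to 19).** This epoxide is cis to O9, so it is cut back to the C1=C10 olefin of allylic alcohol 19. The forward step is a hydroxyl-directed VO(acac)2/hydroperoxide epoxidation, which also leaves the isopropenyl group alone.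

**C9–H bond (19 to 18).** The carbinol comes from enone 18 by an oxazaborolidine-controlled reduction. C9 is kept as a ketone until here because the conjugated C1=C10 bond is then inert while the other olefin is epoxidised.

**C8–H bond (18 to 17).** The carboxyl carbon that the ring expansion leaves on C8 is removed here. An allyl ester is used so that zerovalent palladium and formate can do this at room temperature; a methyl ester would need hot halide conditions that the epoxide, the acetate and the medium-ring dienes would not tolerate. Protonation of the resulting enol sets C8.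

**C3–O acyl bond (17 to 14 and 16).** The C3 angelate goes on as soon as the 4,5-epoxide is in place, again from anhydride 16. No free hydroxyl other than O9 is then present later, and O3 and O9 are never free together.

**C4–C5 epoxide (14 to 13).** This epoxide is trans to O3. It is cut back to the allylic alcohol 13 and made with a peracid, whose sense in medium-ring 2-cycloalkenols is opposite to that of the VO(acac)2 system. Doing it while C9 is still a ketone solves the problem of two like olefins.

**C3–H bond (13 to 12).** An oxazaborolidine-controlled reduction of the C3 enone is needed, and it must leave the C9 ketone. In 12 that ketone sits between a fully substituted C8 and the C10 methyl, which is the basis for the chemoselectivity.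

**C8–O bond (12 to 11).** The oxygen is put on C8 as the acetate itself, by oxidation of the β-keto ester enol. The ester group thus serves as the regiochemical handle that separates C8 from the equally acidic C2 methylene.

**C7–isopropenyl bond (11 to 9 and 10).** In 9 the C7=C8 bond is activated by both the ketone and the ester and has no alkyl group on its α-carbon. It is the one acceptor that a chiral alkenyl–rhodium species should choose, and 9 is achiral, so the ligand alone sets the first stereocentre.

**C6–C7 and C8–C9 bonds (9 to 3 and 6).** This is the key disconnection. Taking out C7–C8 and rejoining C6 to C9 leads to the eight-membered dienedione 3 and the acetylenic ester 6. Cutting here is preferred over any ring-closing disconnection because both trisubstituted ring-cis olefins and both future carbinol carbons are already in 3, and no medium ring has to be closed end to end. The forward reaction must make a C6 carbanion add to the alkyne, close the vinyl anion on C9 and break the C6–C9 bond.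

**Precursors (16 to 15; 6 to 4 and 5; 3 to 2 to 1).** Anhydride 16 is one activation step from acid 15 and is made once for both angeloylations. The ester 6 is one esterification from 4 and 5. The dione 3 follows from commercial diene 1 by allylic oxidation of the two CH2 groups next to the methyl-bearing olefin carbons (diol 2) and oxidation to the ketones.

## Alternatives that were turned down

**Alternative 1: macrocyclising Darzens reaction.** Cutting C1–C10 together with the C10–O bond of the 1,10-epoxide opens the ring to the acyclic aldehyde α-chloro ketone A1. Its chloro-enolate (C10) would add to the C1 aldehyde and the aldolate would displace chloride, closing ring and epoxide at once to give epoxy ketone A2.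
- For: one operation makes the ring and an epoxide. The orthogonal ethers at C3 and C8 tell the oxygens apart from the start, and C7 and C8 come from acyclic chemistry. On both points this plan is stronger than the chosen one.
- Against: a ten-membered ring is closed by an aldol-type step that competes with oligomerisation. The ketone can also enolise toward C8, which risks epimerisation or β-elimination of the ether. Nothing in A1 enforces the cis-epoxide geometry or its face relative to distant centres. A1 needs a long linear synthesis that includes making the C4=C5 Z olefin.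
- Comparison: the chosen route gives up early differentiation of the oxygens but never closes a medium ring end to end and buys both Z olefins.

**Alternative 2: photochemical [2+2] ladder.** Here C3–C4 and C9–C10 are formed between β-alkoxy enone A3 (a six-membered ring holding C4–C9) and silyloxycyclobutene A4 (holding C3, C10, C1, C2). Irradiation would give the six–four–four tricycle A5, and two later fragmentations (retro-aldol across C4–C9, Grob-type across C3–C10) would unzip it to the ten-membered ring.
- For: it is convergent, avoids macrocyclisation as the chosen route does, and carries C7 in with defined configuration before any ring growth. On the last point it is stronger.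
- Against: the cycloaddition must join two fully substituted olefins into a cyclobutane with four contiguous quaternary carbons, with open regiochemistry and several diastereomers. The geometry of the C1=C10 olefin depends on an anti-periplanar fragmentation that those diastereomers do not share. After unzipping, the C5 ketone must be turned into the C4=C5 olefin and C8 still lacks its oxygen.
- Comparison: the chosen route makes its two new bonds thermally at unhindered carbons and has both olefins in place from the first step.

**Alternative 3: zinc insertion and Negishi closure.** Cutting C5–C6 leads to A6, a primary alkyl iodide (C6) tethered to a Z vinyl iodide (C5) with C3, C7, C8 and C9 already set. Zinc insertion into the alkyl iodide and coupling with Pd(PPh3)4, with retention at the vinyl iodide, would give cyclodecadiene A7.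
- For: C7, C8 and C9 are fixed by reliable acyclic methods and the cis C8/C9 diol is locked as an acetonide. This is clearly stronger than the chosen route for those three centres. The Z geometry at C4=C5 is transferred with retention.
- Against: the closure is an entropically costly ten-membered ring formation by an alkylzinc that bears a β-stereocentre. The acetonide does not distinguish O8 (acetate) from O9 (angelate). A6 requires a long linear sequence in which both Z-trisubstituted olefins are constructed.
- Comparison: the chosen route is much shorter to the ring and risk-free in olefin geometry. It pays for this with stereocentres that are set on the ring by conformational and catalyst control.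

Key step: step 4

## Remarks on the chemistry

- Carbocyclic compounds from 7 onward are named with the locants C1–C10 defined in the analysis, not with lowest locants. Descriptors at C4, C7, C9 and C10 change along the route only because substituent priorities change; the SMILES strings are authoritative.
- Commercial diene 1 contains some of the 1,6-dimethyl isomer. It is assumed that material enriched in the 1,5-isomer is used and that regioisomeric products are removed at diol 2 or dione 3.
- Compound 9 is written as its C7=C8 tautomer. It is assumed to equilibrate with the C6=C7 tautomer through their common enolate, and the mixture is used in step 5.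
- Mixed anhydride 16 is made in one batch sized for both angeloylations. It is assumed to keep as a cold toluene solution under argon between its two uses.

## Route

Step 1
Reactants: 1 (1Z,5Z)-1,5-dimethylcycloocta-1,5-diene
Product: 2 (2Z,6Z)-2,6-dimethylcycloocta-2,6-diene-1,5-diol (cis/trans mixture at the two carbinol carbons, used as such)
Conditions: SeO2 (cat., 0.5 equiv), t-BuOOH (5 equiv), salicylic acid (cat.), CH2Cl2, 25 °C
Reagents that add atoms: tert-butyl hydroperoxide, CC(C)(C)OO
Why: Allylic hydroxylation with SeO2 (ene reaction, then [2,3]-sigmatropic shift) occurs at the ring CH2 on the more substituted olefin carbon, that is next to each C–CH3, and returns the double bond to its place with the ring-cis geometry an eight-membered ring enforces; any enone from over-oxidation converges in step 2.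

Step 2
Reactants: 2 (2Z,6Z)-2,6-dimethylcycloocta-2,6-diene-1,5-diol
Product: 3 (2Z,6Z)-2,6-dimethylcycloocta-2,6-diene-1,5-dione (in target numbering: ketones at C9 and C3, olefins C10=C1 and C4=C5, methylenes C2 and C6)
Conditions: MnO2 (activated, excess), CH2Cl2, 25 °C
Reagents that add atoms: none
Why: Neutral heterogeneous oxidation of secondary allylic alcohols to enones, with no acid or base that could move the olefins; both diol diastereomers give the same achiral, twofold-symmetric dione.

Step 3
Reactants: 4 propiolic acid; 5 allyl alcohol
Product: 6 allyl propiolate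
Conditions: DCC, DMAP (cat.), CH2Cl2, −20 → 0 °C
Reagents that add atoms: none
Why: Steglich esterification; low temperature and little DMAP limit amine addition to the ynoate, and the allyl ester is what later allows removal of the carboxyl group at room temperature.

Step 4
Reactants: 3 (2Z,6Z)-2,6-dimethylcycloocta-2,6-diene-1,5-dione; 6 allyl propiolate
Product: 9 allyl 4,10-dimethyl-3,9-dioxocyclodeca-1(10),4,7-triene-8-carboxylate (all three ring olefins ring-cis), via sodium allenolate Michael adduct 7 (not isolated), via fused cyclobutene alkoxide 8 (not isolated)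
Conditions: NaH (1.05 equiv), THF, 0 °C; then 6 (1.1 equiv, slow addition, 0.02 M), −40 → 0 °C; AcOH, −78 °C
Reagents that add atoms: none
Why: Proposed new method: the sodium enolate of 3 (a weak base that leaves the acetylenic C–H of 6 alone) should add through C6 to the terminal carbon of 6 to give allenolate 7, whose ester-bearing carbon C8 attacks the neighbouring C9 carbonyl to form cyclobutene alkoxide 8; retro-aldol cleavage of the strained C6–C9 bond then gives a C6 carbanion delocalised into both the C7=C8(CO2allyl)–C9=O and the C5=C4–C3=O systems, and cold protonation gives 9. The closest known reaction type is the two-carbon ring enlargement of cyclic β-keto ester enolates, and of cyclic enamines, with acetylenic esters through the same cyclobutene; what is new is the donor, the methylene of a vinylogous 1,3-diketone, which keeps an acidic hydrogen on C6 after the Michael step. The only ring closed directly is the four-membered one, in a 4-exo-trig attack of the vinyl anion on the carbonyl; the ten-membered ring is not closed end to end but appears when the bond shared by the four- and eight-membered rings breaks. No stereocentre is created in 9, since C6 and C9 of 7 and 8 end as CH2 and C=O. The step needs C- over O-alkylation and attack at C6, not at the methyl-bearing C4, which is expected for a soft delocalised enolate at its less substituted terminus, and the twofold axis of 3 makes C2 and C6 the same site. It also needs closure of 7 on C9 to outrun proton transfer to C8 from C6–H, C2–H2 or the alkyne C–H; the aprotic medium, the low concentration of 6 and the position of C9 one bond from C6 favour this. If proton transfer wins, the open Michael adduct forms, which is the main risk.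

Step 5
Reactants: 9 allyl 4,10-dimethyl-3,9-dioxocyclodeca-1(10),4,7-triene-8-carboxylate; 10 isopropenylboronic acid pinacol ester
Product: 11 allyl (7S)-7-isopropenyl-4,10-dimethyl-3,9-dioxocyclodeca-1(10),4-diene-8-carboxylate (C8 epimers and enol, used together)
Conditions: [Rh(cod)Cl]2 (3 mol %), (S)-BINAP (7 mol %), K3PO4 (0.5 equiv), 1,4-dioxane/H2O 10:1, 50 °C
Reagents that add atoms: none
Why: Hayashi–Miyaura conjugate addition; C7=C8 is activated by two carbonyl groups and is the only acceptor without an α-alkyl group, so the alkenylrhodium should add at C7 and not at C1 or C5, and the C6=C7 tautomer of 9 would receive the nucleophile at the same carbon. C7 is set by the ligand alone because 9 is achiral; (S)-BINAP is chosen by analogy with ring-cis cycloalkenones, a provisional assignment, and the antipodal ligand would give the mirror-image series.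

Step 6
Reactants: 11 allyl (7S)-7-isopropenyl-4,10-dimethyl-3,9-dioxocyclodeca-1(10),4-diene-8-carboxylate
Product: 12 allyl (7R)-8-acetoxy-7-isopropenyl-4,10-dimethyl-3,9-dioxocyclodeca-1(10),4-diene-8-carboxylate (C8 configuration not assigned)
Conditions: Pb(OAc)4 (1.1 equiv), benzene, 25 °C
Reagents that add atoms: lead tetraacetate, CC(=O)O[Pb](OC(C)=O)(OC(C)=O)OC(C)=O
Why: α-Acetoxylation of a β-keto ester through its enol; C8 is the only carbon flanked by two carbonyl groups and strongly enolised, so the equally acidic but little enolised C2 methylene and the olefins are left. The configuration made at C8 is erased in step 11.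

Step 7
Reactants: 12 allyl (7R)-8-acetoxy-7-isopropenyl-4,10-dimethyl-3,9-dioxocyclodeca-1(10),4-diene-8-carboxylate
Product: 13 allyl (3S,7R)-8-acetoxy-3-hydroxy-7-isopropenyl-4,10-dimethyl-9-oxocyclodeca-1(10),4-diene-8-carboxylate
Conditions: (R)-2-methyl-CBS-oxazaborolidine (0.5 equiv), catecholborane (1.5 equiv), toluene, −78 °C
Reagents that add atoms: none
Why: CBS reduction; the C3 carbonyl binds the catalyst with the α-methylvinyl group as the large substituent and the C2 methylene as the small one, which with the (R)-catalyst gives the (3S)-alcohol. The C9 ketone lies between the fully substituted C8 and the C10 methyl and is electron-poor, so it should not bind, and catecholborane at −78 °C does not hydroborate the isopropenyl group.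

Step 8
Reactants: 13 allyl (3S,7R)-8-acetoxy-3-hydroxy-7-isopropenyl-4,10-dimethyl-9-oxocyclodeca-1(10),4-diene-8-carboxylate
Product: 14 allyl (3S,4R,5S,7R)-8-acetoxy-4,5-epoxy-3-hydroxy-7-isopropenyl-4,10-dimethyl-9-oxocyclodec-1(10)-ene-8-carboxylate
Conditions: mCPBA (1.05 equiv), NaHCO3, CH2Cl2, −20 → 0 °C
Reagents that add atoms: 3-chloroperbenzoic acid, O=C(OO)c1cccc(Cl)c1
Why: Peracid epoxidation of the most electron-rich olefin (trisubstituted, allylic alcohol); the conjugated C1=C10 bond is deactivated and the 1,1-disubstituted isopropenyl group reacts more slowly. In eight- to ten-membered 2-cycloalkenols peracids attack the outer face of the conformer with a pseudo-equatorial hydroxyl and give the epoxide trans to it, the relationship required between O3 and the 4,5-epoxide.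

Step 9
Reactants: 15 angelic acid, (Z)-2-methylbut-2-enoic acid
Product: 16 angelic 2,4,6-trichlorobenzoic anhydride (crude; kept as a toluene solution at −20 °C under argon for steps 10 and 14)
Conditions: 2,4,6-trichlorobenzoyl chloride (1.0 equiv), Et3N (1.05 equiv), THF, 0 → 25 °C; filtration of the ammonium salt, concentration, toluene
Reagents that add atoms: 2,4,6-trichlorobenzoyl chloride, O=C(Cl)c1c(Cl)cc(Cl)cc1Cl
Why: Activation stage of the Yamaguchi esterification, acylation of the triethylammonium carboxylate by the aroyl chloride; no nucleophilic catalyst is present, so the Z geometry of the angeloyl group is kept, and the two ortho chlorines of 16 later steer alcohols to the angeloyl carbonyl.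

Step 10
Reactants: 14 allyl (3S,4R,5S,7R)-8-acetoxy-4,5-epoxy-3-hydroxy-7-isopropenyl-4,10-dimethyl-9-oxocyclodec-1(10)-ene-8-carboxylate; 16 angelic 2,4,6-trichlorobenzoic anhydride
Product: 17 allyl (3S,4S,5S,7R)-8-acetoxy-3-angeloyloxy-4,5-epoxy-7-isopropenyl-4,10-dimethyl-9-oxocyclodec-1(10)-ene-8-carboxylate
Conditions: 16 (3 equiv), Et3N (3 equiv), toluene, 75 °C
Reagents that add atoms: none
Why: Acyl-transfer stage of the Yamaguchi esterification with pre-formed anhydride 16, run without DMAP because nucleophilic catalysts promote Z to E isomerisation to the tiglate; 14 has a single hydroxyl, which attacks the unhindered angeloyl carbonyl, and the amine buffers the aroic acid set free so that the epoxide is not exposed to acid.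

Step 11
Reactants: 17 allyl (3S,4S,5S,7R)-8-acetoxy-3-angeloyloxy-4,5-epoxy-7-isopropenyl-4,10-dimethyl-9-oxocyclodec-1(10)-ene-8-carboxylate
Product: 18 (3S,4S,5S,7R,8S)-8-acetoxy-3-angeloyloxy-4,5-epoxy-7-isopropenyl-4,10-dimethylcyclodec-1(10)-en-9-one
Conditions: Pd(PPh3)4 (5 mol %), HCO2H (3 equiv), Et3N (4 equiv), THF, 25 °C
Reagents that add atoms: none
Why: Palladium-catalysed decarboxylative protonation of an allyl β-keto ester, with formate reducing the allyl fragment; the conditions are near neutral and should spare the epoxide, acetate and angelate. C8 is set when the enol is protonated: delivery of the proton to the face of C8 away from the C7 isopropenyl group leaves the acetoxy group cis to it (8S), and this is the least secure stereocentre of the route.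

Step 12
Reactants: 18 (3S,4S,5S,7R,8S)-8-acetoxy-3-angeloyloxy-4,5-epoxy-7-isopropenyl-4,10-dimethylcyclodec-1(10)-en-9-one
Product: 19 (3S,4S,5S,7R,8S,9R)-8-acetoxy-3-angeloyloxy-4,5-epoxy-7-isopropenyl-4,10-dimethylcyclodec-1(10)-en-9-ol
Conditions: (R)-2-methyl-CBS-oxazaborolidine (1.0 equiv), catecholborane (2 equiv), toluene/CH2Cl2, −78 °C
Reagents that add atoms: none
Why: CBS reduction with the α-methylvinyl group (C10) as the large substituent; the same (R)-catalyst that set C3 gives the C9 carbinol with the hydroxyl cis to the C8 acetoxy group (named 9R here only because C8 outranks C10). Catalyst control has to override the Felkin–Anh preference of the α-acetoxy ketone, which points the other way.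

Step 13
Reactants: 19 (3S,4S,5S,7R,8S,9R)-8-acetoxy-3-angeloyloxy-4,5-epoxy-7-isopropenyl-4,10-dimethylcyclodec-1(10)-en-9-ol
Product: 20 (1R,3S,4S,5S,7R,8S,9S,10S)-8-acetoxy-3-angeloyloxy-1,10:4,5-diepoxy-7-isopropenyl-4,10-dimethylcyclodecan-9-ol
Conditions: VO(acac)2 (5 mol %), t-BuOOH (1.5 equiv, decane), CH2Cl2, 0 → 25 °C
Reagents that add atoms: tert-butyl hydroperoxide, CC(C)(C)OO
Why: Hydroxyl-directed epoxidation; the vanadate ester of O9 delivers oxygen to the adjacent C1=C10 bond from the face of the hydroxyl, which in medium-ring 2-cycloalkenols gives the cis epoxy alcohol, and the isopropenyl and angelate olefins have no allylic hydroxyl and stay untouched.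

Step 14
Reactants: 20 (1R,3S,4S,5S,7R,8S,9S,10S)-8-acetoxy-3-angeloyloxy-1,10:4,5-diepoxy-7-isopropenyl-4,10-dimethylcyclodecan-9-ol; 16 angelic 2,4,6-trichlorobenzoic anhydride
Product: 21 (1R,3S,4S,5S,7R,8S,9S,10R)-8-acetoxy-3,9-bis(angeloyloxy)-1,10:4,5-diepoxy-7-isopropenyl-4,10-dimethylcyclodecane (the target)
Conditions: 16 (6 equiv), Et3N (6 equiv), toluene, 75 °C
Reagents that add atoms: none
Why: Acyl-transfer stage of the Yamaguchi esterification at the last, hindered hydroxyl with anhydride 16 and no DMAP, to avoid tiglate formation; a large excess of 16 is used so that acylation of O9 outpaces migration of the neighbouring acetyl group from O8.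

## Compound list

1 | (1Z,5Z)-1,5-dimethylcycloocta-1,5-diene | C/C1=C/CC/C(C)=C\CC1 | starting material
2 | (2Z,6Z)-2,6-dimethylcycloocta-2,6-diene-1,5-diol, cis/trans mixture | OC1/C(C)=C\CC(O)/C(C)=C\C1 | intermediate
3 | (2Z,6Z)-2,6-dimethylcycloocta-2,6-diene-1,5-dione | O=C1/C(C)=C\CC(=O)/C(C)=C\C1 | intermediate
4 | propiolic acid | C#CC(=O)O | starting material
5 | allyl alcohol | C=CCO | starting material
6 | allyl propiolate | C#CC(=O)OCC=C | intermediate
7 | sodium allenolate Michael adduct (C6 of the dione bonded to C7 of CH=C=C(ONa)O-allyl), racemic | O=C1/C(C)=C\CC(=O)/C(C)=C\C1C=C=C([O-])OCC=C.[Na+] | intermediate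
8 | fused cyclobutene alkoxide (four-membered ring C6–C7=C8–C9 on the eight-membered ring, ONa on C9, CO2allyl on C8), racemic | C=CCOC(=O)C1=CC2/C=C(C)\C(=O)C/C=C(C)\C12[O-].[Na+] | intermediate
9 | allyl 4,10-dimethyl-3,9-dioxocyclodeca-1(10),4,7-triene-8-carboxylate, all ring olefins ring-cis | C=CCOC(=O)/C1=C/C/C=C(C)\C(=O)C/C=C(C)\C1=O | intermediate
10 | isopropenylboronic acid pinacol ester | CC(=C)B1OC(C)(C)C(C)(C)O1 | starting material
11 | allyl (7S)-7-isopropenyl-4,10-dimethyl-3,9-dioxocyclodeca-1(10),4-diene-8-carboxylate, C8 epimers | C=C(C)[C@H]1C/C=C(C)\C(=O)C/C=C(C)\C(=O)C1C(=O)OCC=C | intermediate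
12 | allyl (7R)-8-acetoxy-7-isopropenyl-4,10-dimethyl-3,9-dioxocyclodeca-1(10),4-diene-8-carboxylate, C8 not assigned | C=C(C)[C@H]1C/C=C(C)\C(=O)C/C=C(C)\C(=O)C1(OC(C)=O)C(=O)OCC=C | intermediate
13 | allyl (3S,7R)-8-acetoxy-3-hydroxy-7-isopropenyl-4,10-dimethyl-9-oxocyclodeca-1(10),4-diene-8-carboxylate | C=C(C)[C@H]1C/C=C(C)\[C@@H](O)C/C=C(C)\C(=O)C1(OC(C)=O)C(=O)OCC=C | intermediate
14 | allyl (3S,4R,5S,7R)-8-acetoxy-4,5-epoxy-3-hydroxy-7-isopropenyl-4,10-dimethyl-9-oxocyclodec-1(10)-ene-8-carboxylate | C=C(C)[C@H]1C[C@@H]2O[C@]2(C)[C@@H](O)C/C=C(C)\C(=O)C1(OC(C)=O)C(=O)OCC=C | intermediate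
15 | angelic acid, (Z)-2-methylbut-2-enoic acid | C/C=C(/C)C(=O)O | starting material
16 | angelic 2,4,6-trichlorobenzoic anhydride | C/C=C(/C)C(=O)OC(=O)c1c(Cl)cc(Cl)cc1Cl | intermediate
17 | allyl (3S,4S,5S,7R)-8-acetoxy-3-angeloyloxy-4,5-epoxy-7-isopropenyl-4,10-dimethyl-9-oxocyclodec-1(10)-ene-8-carboxylate | C=C(C)[C@H]1C[C@@H]2O[C@]2(C)[C@@H](OC(=O)/C(C)=C\C)C/C=C(C)\C(=O)C1(OC(C)=O)C(=O)OCC=C | intermediate
18 | (3S,4S,5S,7R,8S)-8-acetoxy-3-angeloyloxy-4,5-epoxy-7-isopropenyl-4,10-dimethylcyclodec-1(10)-en-9-one | C=C(C)[C@H]1C[C@@H]2O[C@]2(C)[C@@H](OC(=O)/C(C)=C\C)C/C=C(C)\C(=O)[C@H]1OC(C)=O | intermediate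
19 | (3S,4S,5S,7R,8S,9R)-8-acetoxy-3-angeloyloxy-4,5-epoxy-7-isopropenyl-4,10-dimethylcyclodec-1(10)-en-9-ol | C=C(C)[C@H]1C[C@@H]2O[C@]2(C)[C@@H](OC(=O)/C(C)=C\C)C/C=C(C)\[C@@H](O)[C@H]1OC(C)=O | intermediate
20 | (1R,3S,4S,5S,7R,8S,9S,10S)-8-acetoxy-3-angeloyloxy-1,10:4,5-diepoxy-7-isopropenyl-4,10-dimethylcyclodecan-9-ol | C=C(C)[C@H]1C[C@@H]2O[C@]2(C)[C@@H](OC(=O)/C(C)=C\C)C[C@H]2O[C@@]2(C)[C@@H](O)[C@H]1OC(C)=O | intermediate
21 | (1R,3S,4S,5S,7R,8S,9S,10R)-8-acetoxy-3,9-bis(angeloyloxy)-1,10:4,5-diepoxy-7-isopropenyl-4,10-dimethylcyclodecane | C=C(C)[C@H]1C[C@@H]2O[C@]2(C)[C@@H](OC(=O)/C(C)=C\C)C[C@H]2O[C@@]2(C)[C@@H](OC(=O)/C(C)=C\C)[C@H]1OC(C)=O | target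

## Step count and least certain steps

Total: 14 steps. Longest linear sequence: 12 steps (steps 1, 2, 4 to 8 and 10 to 14, from diene 1); steps 3 and 9 are one-step side branches.

**Step 4 (key step, proposed new method).** The most likely failure is proton transfer to the vinyl anion of 7 before the four-membered ring closes, because the donor carbon keeps an acidic hydrogen and a second acidic methylene sits across the ring; O-alkylation and a second addition of 6 are lesser risks. Fallback, from 3 back to 9, by the known enamine version of the same ring enlargement, which has no free vinyl anion. Condensation of 3 with pyrrolidine (TsOH cat., benzene, water removal) should give the push–pull dienamine 9-(pyrrolidin-1-yl)-4,10-dimethylcycloocta-1(10),4,6(9)-trien-3-one F1. Warming F1 with 6 in acetonitrile should give, by stepwise [2+2] addition at the C6=C9 enamine bond and opening of the aminocyclobutene, the ring-enlarged dienamine ester F2. Aqueous acetic acid then hydrolyses F2 to 9 as its tautomer mixture.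

**Step 5.** Under aqueous base 9 may sit largely as its delocalised enolate, which is no acceptor, and face discrimination on a mobile ten-membered acceptor that can tautomerise may be poor. Fallback, from 9 back to 13, without a chiral catalyst at this stage. Addition of (CH2=C(CH3))2CuMgBr (from isopropenylmagnesium bromide and CuI, THF, −78 °C) should give racemic keto ester F3, and Pb(OAc)4 the racemic acetoxy keto ester F4. The (R)-CBS reduction of step 7 then converts the two enantiomers into diastereomers, 13 and the (3S,7S)-isomer F5, which are separated by chromatography at the cost of half the material.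

**Step 8.** Facial selectivity rests on a medium-ring trend that has not been tested on a ten-membered, methyl-substituted olefin, and the isopropenyl group may be epoxidised as well. Fallback, from 12 back to 17, which reverses both the carbinol and the reagent. The (S)-CBS catalyst with catecholborane should give the (3R)-alcohol F6. VO(acac)2/t-BuOOH should then give the epoxide cis to that hydroxyl, with the same 4,5-epoxide configuration as in 14, as epoxy alcohol F7, without touching the isopropenyl group. Mitsunobu esterification of F7 with 15 (PPh3, DIAD, toluene) inverts C3 and gives 17 directly.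

**Step 11.** Protonation may occur on the other face of C8, the acetoxy ketone may drift toward the other epimer under the amine base, and C-allylation may compete. Fallback, from 11 back to 18, in which oxygen and not hydrogen enters C8 last, so that the same facial preference gives the opposite configuration. (R)-CBS reduction of 11, with the enolised keto ester shielded as its boron enolate, should give the (3S)-alcohol F8. mCPBA gives epoxy alcohol F9, and Pd(PPh3)4 with HCO2H/Et3N the decarboxylated enone F10 (C8 as CH2). Acylation with anhydride 16 (Et3N, toluene, 75 °C) gives angelate F11, and Mn(OAc)3 in hot benzene acetoxylates the α'-carbon C8 of the enone to give 18.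

**Step 12.** Catalyst and substrate preferences are opposed, so poor facial selectivity is likely, and borane may be slow at a ketone next to an acetoxy-bearing carbon. Fallback, from 18 to 21, which uses the substrate preference. Luche reduction (NaBH4, CeCl3·7H2O, MeOH, −78 °C) should give the 9-epimeric alcohol F12 with the hydroxyl trans to the acetoxy group. mCPBA then epoxidises C1=C10 trans to that hydroxyl, which is the target configuration at C1 and C10, to give diepoxy alcohol F13. Mitsunobu esterification of F13 with 15 (PPh3, DIAD) inverts C9 and gives 21 without steps 13 and 14.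

## Further compounds

F1 | step 4 | 9-(pyrrolidin-1-yl)-4,10-dimethylcycloocta-1(10),4,6(9)-trien-3-one (target locants) | O=C1C/C=C(C)\C(N2CCCC2)=C/C=C1/C
F2 | step 4 | allyl 9-(pyrrolidin-1-yl)-4,10-dimethyl-3-oxocyclodeca-1(10),4,6,8-tetraene-8-carboxylate | C=CCOC(=O)C1=C(N2CCCC2)/C(C)=C\CC(=O)/C(C)=C\C=C1
F3 | step 5 | racemic allyl 7-isopropenyl-4,10-dimethyl-3,9-dioxocyclodeca-1(10),4-diene-8-carboxylate | C=C(C)C1C/C=C(C)\C(=O)C/C=C(C)\C(=O)C1C(=O)OCC=C
F4 | step 5 | racemic allyl 8-acetoxy-7-isopropenyl-4,10-dimethyl-3,9-dioxocyclodeca-1(10),4-diene-8-carboxylate | C=C(C)C1C/C=C(C)\C(=O)C/C=C(C)\C(=O)C1(OC(C)=O)C(=O)OCC=C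
F5 | step 5 | allyl (3S,7S)-8-acetoxy-3-hydroxy-7-isopropenyl-4,10-dimethyl-9-oxocyclodeca-1(10),4-diene-8-carboxylate | C=C(C)[C@@H]1C/C=C(C)\[C@@H](O)C/C=C(C)\C(=O)C1(OC(C)=O)C(=O)OCC=C
F6 | step 8 | allyl (3R,7R)-8-acetoxy-3-hydroxy-7-isopropenyl-4,10-dimethyl-9-oxocyclodeca-1(10),4-diene-8-carboxylate | C=C(C)[C@H]1C/C=C(C)\[C@H](O)C/C=C(C)\C(=O)C1(OC(C)=O)C(=O)OCC=C
F7 | step 8 | allyl (3R,4R,5S,7R)-8-acetoxy-4,5-epoxy-3-hydroxy-7-isopropenyl-4,10-dimethyl-9-oxocyclodec-1(10)-ene-8-carboxylate | C=C(C)[C@H]1C[C@@H]2O[C@]2(C)[C@H](O)C/C=C(C)\C(=O)C1(OC(C)=O)C(=O)OCC=C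
F8 | step 11 | allyl (3S,7S)-3-hydroxy-7-isopropenyl-4,10-dimethyl-9-oxocyclodeca-1(10),4-diene-8-carboxylate | C=C(C)[C@H]1C/C=C(C)\[C@@H](O)C/C=C(C)\C(=O)C1C(=O)OCC=C
F9 | step 11 | allyl 4,5-epoxy-3-hydroxy-7-isopropenyl-4,10-dimethyl-9-oxocyclodec-1(10)-ene-8-carboxylate, C3, C4, C5 and C7 as in 14 | C=C(C)[C@H]1C[C@@H]2O[C@]2(C)[C@@H](O)C/C=C(C)\C(=O)C1C(=O)OCC=C
F10 | step 11 | 4,5-epoxy-3-hydroxy-7-isopropenyl-4,10-dimethylcyclodec-1(10)-en-9-one, C3, C4, C5 and C7 as in 14 | C=C(C)[C@H]1C[C@@H]2O[C@]2(C)[C@@H](O)C/C=C(C)\C(=O)C1
F11 | step 11 | 3-angeloyloxy-4,5-epoxy-7-isopropenyl-4,10-dimethylcyclodec-1(10)-en-9-one, C3, C4, C5 and C7 as in 18 | C=C(C)[C@H]1C[C@@H]2O[C@]2(C)[C@@H](OC(=O)/C(C)=C\C)C/C=C(C)\C(=O)C1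
F12 | step 12 | 9-epimer of 19 (hydroxyl trans to the C8 acetoxy group) | C=C(C)[C@H]1C[C@@H]2O[C@]2(C)[C@@H](OC(=O)/C(C)=C\C)C/C=C(C)\[C@H](O)[C@H]1OC(C)=O
F13 | step 12 | 9-epimer of 20 (1,10-epoxide as in the target, hydroxyl trans to it) | C=C(C)[C@H]1C[C@@H]2O[C@]2(C)[C@@H](OC(=O)/C(C)=C\C)C[C@H]2O[C@@]2(C)[C@H](O)[C@H]1OC(C)=O
A1 | alternative 1 | acyclic C1 aldehyde C10 chloro ketone with C3 TBS ether, C7 isopropenyl and C8 4-methoxybenzyl ether | O=CC[C@H](O[Si](C)(C)C(C)(C)C)/C(C)=C\C[C@H](C(C)=C)[C@H](OCc1ccc(OC)cc1)C(=O)C(C)Cl
A2 | alternative 1 | ten-membered 1,10-epoxy-9-ketone with C8 4-methoxybenzyl ether and C3 TBS ether | C=C(C)[C@H]1C/C=C(C)\[C@@H](O[Si](C)(C)C(C)(C)C)C[C@H]2O[C@@]2(C)C(=O)[C@H]1OCc1ccc(OC)cc1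
A3 | alternative 2 | 5-isopropenyl-3-(4-methoxybenzyloxy)-2-methylcyclohex-2-enone, single enantiomer | CC1=C(OCc2ccc(OC)cc2)C[C@@H](C(C)=C)CC1=O
A4 | alternative 2 | 3-ethoxy-2-methyl-1-(triethylsilyloxy)cyclobutene, racemic | CC1=C(O[Si](CC)(CC)CC)CC1OCC
A5 | alternative 2 | six–four–four tricyclic photoadduct | C[C@]12C(=O)C[C@H](C(C)=C)C[C@@]1(OCc3ccc(OC)cc3)[C@]3(C)[C@@H](OCC)C[C@]23O[Si](CC)(CC)CC
A6 | alternative 3 | acyclic C6 alkyl iodide C5 (Z)-vinyl iodide with C8/C9 acetonide, C3 TBS ether and C7 isopropenyl | I/C=C(C)\[C@@H](O[Si](C)(C)C(C)(C)C)C/C=C(C)\[C@H]1OC(C)(C)O[C@H]1[C@H](CI)C(C)=C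
A7 | alternative 3 | (1(10)Z,4Z)-cyclodecadiene with C8/C9 acetonide, C3 TBS ether and C7 isopropenyl | C=C(C)[C@H]1C/C=C(C)\[C@@H](O[Si](C)(C)C(C)(C)C)C/C=C(C)\[C@H]2OC(C)(C)O[C@@H]12
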